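The flavone is disconnected at the C2–C3 bond of ring C. C3, already carrying its methoxy group, is the α-carbon of a ring A ω-methoxyacetophenone; C2 is the carboxyl carbon of ring B, parked as an aryl ester on the ring A phenol oxygen that later becomes O1. A base-induced O-to-C aroyl shift (Baker–Venkataraman) joins C2 to C3 and delivers the 2-methoxy-1,3-diketone in one operation, closing no ring. The precursor is 2-(methoxyacetyl)-3,4,5,6-tetramethoxyphenyl 2-benzyloxy-4-methoxybenzoate; its benzyl ether keeps the 2'-oxygen silent during acid ring closure and is removed together with the chelated 5-methyl ether by BCl3.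

Key step: step 7

Remark: in ketone 8 the acyl-bearing carbon becomes C4a and the hydroxyl carbon becomes C8a (its oxygen O1). The three methoxy carbons that follow become C8, C7 and C6, and the methoxy carbon on the other side of the acyl group becomes C5. Diketone 14 is drawn in the diketo form; it should exist as a keto–enol mixture and its central carbon is not a defined stereocentre. Because BCl3 cleaves aryl benzyl ethers, the end game uses one BCl3 step for both the benzyl and the 5-methyl ether.

Step 1
Reactants: 1 1,2,3,4-tetramethoxybenzene
Product: 3 2,3,4,5-tetramethoxybenzaldehyde, via iminium salt 2 (not isolated)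
Conditions: POCl3, DMF, 0 → 80 °C; then ice-water
Reagents that add atoms: N,N-dimethylformamide, CN(C)C=O (formyl carbon); water, O (carbonyl oxygen)
Why: Vilsmeier–Haack formylation; the two free ring positions are equivalent by symmetry and each lies para to one methoxy group and ortho to another, so a single aldehyde should form after hydrolysis of the iminium salt.

Step 2
Reactants: 3 2,3,4,5-tetramethoxybenzaldehyde
Product: 5 2,3,4,5-tetramethoxyphenol, via aryl formate 4 (not isolated)
Conditions: mCPBA, CH2Cl2, 0 °C → rt; NaHCO3 wash; then K2CO3 (cat.), MeOH, rt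
Reagents that add atoms: mCPBA, O=C(OO)c1cccc(Cl)c1 (the phenol oxygen)
Why: Baeyer–Villiger (Dakin-type) oxidation, in which the electron-rich aryl group with ortho and para methoxy donors migrates in preference to hydrogen, and mild methanolysis of the formate should free the phenol.

Step 3
Reactants: 5 2,3,4,5-tetramethoxyphenol; 6 methoxyacetyl chloride
Product: 7 2,3,4,5-tetramethoxyphenyl methoxyacetate
Conditions: Et3N, DMAP (cat.), CH2Cl2, 0 °C → rt
Reagents that add atoms: none
Why: DMAP-catalysed O-acylation of a phenol by an acid chloride (nucleophilic acyl substitution), for which no competing nucleophile is present.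

Step 4
Reactants: 7 2,3,4,5-tetramethoxyphenyl methoxyacetate
Product: 8 1-(2-hydroxy-3,4,5,6-tetramethoxyphenyl)-2-methoxyethan-1-one
Conditions: BF3·OEt2 (neat), 70 °C; then H2O
Reagents that add atoms: none
Why: Fries rearrangement, in which the BF3-activated methoxyacetyl group can migrate only to the single unsubstituted ring carbon, which lies ortho to the ester oxygen, and binding of boron between the new carbonyl and the phenol oxygen should pull the shift forward.

Step 5
Reactants: 9 2-hydroxy-4-methoxybenzoic acid
Product: 11 2-benzyloxy-4-methoxybenzoic acid, via benzyl ester 10 (not isolated)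
Conditions: BnBr, K2CO3, DMF, 60 °C; then NaOH, MeOH/H2O, reflux; HCl
Reagents that add atoms: benzyl bromide, BrCc1ccccc1; sodium hydroxide, [Na+].[OH-] (one carboxyl oxygen after ester hydrolysis)
Why: Williamson O-benzylation of both the phenoxide and the carboxylate, followed by saponification of the benzyl ester, to which the aryl benzyl ether is inert.

Step 6
Reactants: 11 2-benzyloxy-4-methoxybenzoic acid; 8 1-(2-hydroxy-3,4,5,6-tetramethoxyphenyl)-2-methoxyethan-1-one
Product: 13 2-(methoxyacetyl)-3,4,5,6-tetramethoxyphenyl 2-benzyloxy-4-methoxybenzoate, via acid chloride 12 (not isolated)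
Conditions: (COCl)2, DMF (cat.), CH2Cl2, rt; evaporate; then 8, pyridine, DMAP (cat.), CH2Cl2, rt → 40 °C
Reagents that add atoms: none
Why: Acid chloride formation followed by DMAP-catalysed esterification of the hindered, hydrogen-bonded phenol; pyridine is too weak a base to enolise the ketone, so the ester should be isolable without premature acyl shift.

Step 7
Reactants: 13 2-(methoxyacetyl)-3,4,5,6-tetramethoxyphenyl 2-benzyloxy-4-methoxybenzoate
Product: 14 1-(2-benzyloxy-4-methoxyphenyl)-3-(2-hydroxy-3,4,5,6-tetramethoxyphenyl)-2-methoxypropane-1,3-dione
Conditions: KOtBu (3 equiv), THF, 0 °C → rt; then AcOH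
Reagents that add atoms: none
Why: tert-Butoxide removes a proton from the CH2 group between the ketone and the methoxy group, and the potassium enolate, held next to the aryl ester, adds through carbon to the benzoate carbonyl in a six-membered cyclic transition state; collapse of the tetrahedral adduct expels the ring A phenoxide, so the aroyl group moves from oxygen to carbon and the C2–C3 bond of the future ring C is formed. This is a Baker–Venkataraman rearrangement, an intramolecular Claisen-type acyl transfer well established for ortho-aroyloxy ω-methoxyacetophenones. No ring is closed, since the cyclic arrangement exists only in the transition state and ring C is closed in step 8. The new methine carbon between the two carbonyl groups is freely enolisable, so it forms without control as a racemic, tautomerising centre and becomes sp2 in step 8. The selectivity required is acyl transfer over ester cleavage, secured by a hindered non-nucleophilic alkoxide in dry aprotic THF, by the ortho-benzyloxy group shielding the benzoate carbonyl from external nucleophiles, and by the proximity of the enolate; the methoxyacetyl CH2 is the only acidic C–H, so C-acylation can occur nowhere else. More than two equivalents of base are used because the product is deprotonated twice (phenoxide and β-diketonate), which should make the transfer irreversible.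

Step 8
Reactants: 14 1-(2-benzyloxy-4-methoxyphenyl)-3-(2-hydroxy-3,4,5,6-tetramethoxyphenyl)-2-methoxypropane-1,3-dione
Product: 15 2-(2-benzyloxy-4-methoxyphenyl)-3,5,6,7,8-pentamethoxy-4H-chromen-4-one
Conditions: H2SO4 (cat.), AcOH, 50 °C
Reagents that add atoms: none
Why: Acid-catalysed cyclodehydration (flavone ring closure), in which the ring A phenol adds 6-exo-trig to the ring B ketone and water is lost to give the pyranone; the benzyl ether should survive catalytic acid at this temperature and keeps the ring B oxygen from closing the isomeric chromone.

Step 9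
Reactants: 15 2-(2-benzyloxy-4-methoxyphenyl)-3,5,6,7,8-pentamethoxy-4H-chromen-4-one
Product: 16 5,2'-dihydroxy-3,6,7,8,4'-pentamethoxyflavone
Conditions: BCl3 (5 equiv), pentamethylbenzene, CH2Cl2, −78 → 0 °C; then MeOH, H2O
Reagents that add atoms: none
Why: Chelation-assisted ether cleavage, in which BCl3 bound between C4=O and the peri 5-methoxy oxygen lets chloride remove that methyl group, while the same Lewis acid ionises the aryl benzyl ether and pentamethylbenzene traps the benzyl cation by Friedel–Crafts alkylation; the unchelated methyl ethers at C3, C6, C7, C8 and C4' should persist at or below 0 °C.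

Compound list
1 | 1,2,3,4-tetramethoxybenzene | COc1ccc(OC)c(OC)c1OC | starting material
2 | N,N-dimethyl-(2,3,4,5-tetramethoxybenzylidene)iminium dichlorophosphate (formed in the flask, not isolated) | C[N+](C)=Cc1cc(OC)c(OC)c(OC)c1OC.[O-]P(=O)(Cl)Cl | intermediate
3 | 2,3,4,5-tetramethoxybenzaldehyde | O=Cc1cc(OC)c(OC)c(OC)c1OC | intermediate
4 | 2,3,4,5-tetramethoxyphenyl formate (formed in the flask, not isolated) | O=COc1cc(OC)c(OC)c(OC)c1OC | intermediate
5 | 2,3,4,5-tetramethoxyphenol | Oc1cc(OC)c(OC)c(OC)c1OC | intermediate
6 | methoxyacetyl chloride | COCC(=O)Cl | starting material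
7 | 2,3,4,5-tetramethoxyphenyl methoxyacetate | COCC(=O)Oc1cc(OC)c(OC)c(OC)c1OC | intermediate
8 | 1-(2-hydroxy-3,4,5,6-tetramethoxyphenyl)-2-methoxyethan-1-one | COCC(=O)c1c(O)c(OC)c(OC)c(OC)c1OC | intermediate
9 | 2-hydroxy-4-methoxybenzoic acid | COc1ccc(C(=O)O)c(O)c1 | starting material
10 | benzyl 2-benzyloxy-4-methoxybenzoate (formed in the flask, not isolated) | COc1ccc(C(=O)OCc2ccccc2)c(OCc2ccccc2)c1 | intermediate
11 | 2-benzyloxy-4-methoxybenzoic acid | COc1ccc(C(=O)O)c(OCc2ccccc2)c1 | intermediate
12 | 2-benzyloxy-4-methoxybenzoyl chloride (formed in the flask, not isolated) | COc1ccc(C(=O)Cl)c(OCc2ccccc2)c1 | intermediate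
13 | 2-(methoxyacetyl)-3,4,5,6-tetramethoxyphenyl 2-benzyloxy-4-methoxybenzoate | COCC(=O)c1c(OC)c(OC)c(OC)c(OC)c1OC(=O)c1ccc(OC)cc1OCc1ccccc1 | intermediate
14 | 1-(2-benzyloxy-4-methoxyphenyl)-3-(2-hydroxy-3,4,5,6-tetramethoxyphenyl)-2-methoxypropane-1,3-dione (central carbon unassigned, tautomerising) | COc1ccc(C(=O)C(OC)C(=O)c2c(O)c(OC)c(OC)c(OC)c2OC)c(OCc2ccccc2)c1 | intermediate
15 | 2-(2-benzyloxy-4-methoxyphenyl)-3,5,6,7,8-pentamethoxy-4H-chromen-4-one | COc1ccc(-c2oc3c(OC)c(OC)c(OC)c(OC)c3c(=O)c2OC)c(OCc2ccccc2)c1 | intermediate
16 | 5,2'-dihydroxy-3,6,7,8,4'-pentamethoxyflavone (5-hydroxy-2-(2-hydroxy-4-methoxyphenyl)-3,6,7,8-tetramethoxy-4H-chromen-4-one) | COc1ccc(-c2oc3c(OC)c(OC)c(OC)c(O)c3c(=O)c2OC)c(O)c1 | target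

Total step count: 9. Longest linear sequence: 8 steps (steps 1, 2, 3, 4, 6, 7, 8, 9); step 5 is a one-step branch that joins at step 6.

Steps most likely to fail

1. Step 7. Alkoxide or adventitious hydroxide may cleave the aryl ester faster than the enolate attacks it, or the diketonate may fragment by retro-Claisen cleavage on long exposure to base. The fallback is an Allan–Robinson condensation that sets out from ketone 8 and acid 11. Acid 11 would be converted with DCC in CH2Cl2 into 2-benzyloxy-4-methoxybenzoic anhydride F1 and with KOH in MeOH into potassium 2-benzyloxy-4-methoxybenzoate F2. Ketone 8 would be heated with F1 and F2 as a melt at about 175 °C and then treated briefly with aqueous-ethanolic KOH. O-Aroylation, acyl migration and ring closure should then occur in one pot, and the route is rejoined at flavone 15.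

2. Step 9. Ether cleavage may lose selectivity once boron is bound at O5 and C4=O, with further demethylation at O6 or O3, or untrapped benzyl cation may alkylate ring B. The fallback sets out from 15 and separates the two deprotections by mechanism. Hydrogenolysis (H2, Pd/C, EtOAc–MeOH, rt) should give 2-(2-hydroxy-4-methoxyphenyl)-3,5,6,7,8-pentamethoxy-4H-chromen-4-one F3. Concentrated HCl in EtOH at reflux should then remove only the 5-methyl group, which is activated by the peri carbonyl, and the route ends at target 16.

3. Step 4. De-acylation back to the phenol and Lewis-acid attack on the flanking methyl ethers may compete with acyl migration. The fallback sets out from phenol 5, which would be methylated (Me2SO4, K2CO3, acetone, reflux) to pentamethoxybenzene F4. Friedel–Crafts acylation of F4 with 6 and AlCl3 in Et2O (0 °C → rt) at the single free ring carbon should give 2-methoxy-1-(pentamethoxyphenyl)ethan-1-one F5, which is not isolated. Its aluminium chelate should lose one of the two equivalent ortho methyl groups, and the route is rejoined at ketone 8.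

Further compounds
F1 | step 7 | 2-benzyloxy-4-methoxybenzoic anhydride | COc1ccc(C(=O)OC(=O)c2ccc(OC)cc2OCc2ccccc2)c(OCc2ccccc2)c1
F2 | step 7 | potassium 2-benzyloxy-4-methoxybenzoate | COc1ccc(C(=O)[O-])c(OCc2ccccc2)c1.[K+]
F3 | step 9 | 2-(2-hydroxy-4-methoxyphenyl)-3,5,6,7,8-pentamethoxy-4H-chromen-4-one | COc1ccc(-c2oc3c(OC)c(OC)c(OC)c(OC)c3c(=O)c2OC)c(O)c1
F4 | step 4 | pentamethoxybenzene | COc1cc(OC)c(OC)c(OC)c1OC
F5 | step 4 | 2-methoxy-1-(pentamethoxyphenyl)ethan-1-one | COCC(=O)c1c(OC)c(OC)c(OC)c(OC)c1OC
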